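**Plan**

1. Numbering used throughout: ring C1 (stereocentre)–C2H2–C3H=C4(C4'H2OH)–C5–C6–C7H=C8(Me)–C9–C10–C11H=C12(Me)–C13–C14–C1; side chain C15(=C16H2)–C17–C18–C19H=C20Me2.
2. Retrosynthesis: cut O–Si and C15=C16 (methylenation of a C15 ketone), then the ring bond C2–C3 (alkenyl iodide at C3, homoenolate at C2), then the cyclopropane bonds of C2 (CH2 from a gem-dizinc reagent), C15–C17 (Grignard), C13–C14 (allyl–alkyl coupling), C4–C4' (formaldehyde), and C3≡C4 back to the methyl ketone of nerylacetone.
3. Forward: the open chain C3–C20 is built linearly from nerylacetone (C3–C13), a three-carbon acetal Grignard reagent (C14, C1, C15) and the homoprenyl Grignard reagent (C17–C20). The only ring before the key step is the cyclopropanol C15–C1–C2; the 14-membered ring is closed third from last.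
4. Enabling feature: the exocyclic methylene carbon C15 sits on stereocentre C1, which sits on ring CH2 C2. C15 is therefore a latent ketone and C2 its β-carbon (a homoenolate position). Tying C15, C1 and C2 into a cyclopropanol stores the strain that drives C15–C2 cleavage and C2–C3 bond formation on palladium.
5. Stereochemistry: C1 comes from an organocatalytic aldehyde α-chlorination, is inverted once in the SN2 closure of the cyclopropanol, and is then untouched. 7Z comes from nerylacetone, 11E from E-selective SeO2 oxidation, and the C3=C4 geometry from syn hydro-hydroxymethylation of a silylalkyne, retentive iododesilylation and retentive coupling.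

Key step: step 12

Assumption: nerylacetone is used as the pure 5Z isomer, and the (2S,5S) enantiomer of the chlorination catalyst is taken to give the (R)-chloride; if the sense is the reverse, the antipode is used and nothing else changes.

**Route**

Step 1
Reactants: 1 nerylacetone
Product: 4 [(5Z)-6,10-dimethylundeca-5,9-dien-1-yn-1-yl]trimethylsilane, via enol diethyl phosphate 2 (not isolated), via lithium acetylide 3 (not isolated)
Conditions: LiN(i-Pr)2 (1.1 equiv), THF, −78 °C; ClP(O)(OEt)2, −78 °C to rt; LiN(i-Pr)2 (2.3 equiv), −78 °C to rt; Me3SiCl, −78 °C to rt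
Reagents that add atoms: chlorotrimethylsilane C[Si](C)(C)Cl
Why: Kinetic deprotonation of the methyl group, O-phosphorylation and double elimination of the enol phosphate (methyl ketone to alkyne conversion) should give the acetylide, which is C-silylated, the 5Z alkene being untouched.

Step 2
Reactants: 4 silyl enyne
Product: 5 (2E,5Z)-6,10-dimethyl-2-[(trimethylsilyl)methylidene]undeca-5,9-dien-1-yl triisopropylsilyl ether (Me3Si on C3 cis to C5)
Conditions: Ni(cod)2 (10 mol%), IMes·HCl (10 mol%), KOt-Bu (10 mol%), (CH2O)n (3 equiv), i-Pr3SiH (2 equiv), THF, 45 °C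
Reagents that add atoms: paraformaldehyde (as formaldehyde) C=O; triisopropylsilane CC(C)[SiH](C(C)C)C(C)C
Why: Nickel-catalysed reductive alkyne–aldehyde coupling, in which oxidative cyclisation on zerovalent nickel forms the C–C bond at the alkyne carbon remote from silicon and the silane then delivers H cis to the new CH2OSi group, so that Me3Si should end cis to the C5 chain and the alcohol should emerge as its TIPS ether.

Step 3
Reactants: 5 vinylsilane TIPS ether
Product: 6 (2E,6Z,10E)-2,6-dimethyl-10-{[(triisopropylsilyl)oxy]methyl}-11-(trimethylsilyl)undeca-2,6,10-trien-1-ol (C13 alcohol)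
Conditions: SeO2 (0.2 equiv), t-BuOOH (3 equiv), salicylic acid (0.1 equiv), CH2Cl2, 0 °C to rt, stopped at partial conversion
Reagents that add atoms: tert-butyl hydroperoxide CC(C)(C)OO
Why: Riley allylic oxidation (ene reaction, then [2,3]-shift) should go to the most accessible trisubstituted alkene, the terminal isopropylidene group, and by its known preference to the methyl group trans to the chain, which sets 11E.

Step 4
Reactants: 6 C13 allylic alcohol
Product: 7 [(1E,5Z,9E)-11-bromo-6,10-dimethyl-2-{[(triisopropylsilyl)oxy]methyl}undeca-1,5,9-trien-1-yl]trimethylsilane (C13 bromide)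
Conditions: CBr4, PPh3, CH2Cl2, −20 to 0 °C; used crude
Reagents that add atoms: tetrabromomethane BrC(Br)(Br)Br
Why: Appel bromination of a primary allylic alcohol at low temperature should proceed without allylic transposition or loss of the 11E geometry.

Step 5
Reactants: 7 C13 allylic bromide; 8 2-(2-bromoethyl)-1,3-dioxolane
Product: 10 2-[(4E,8Z,12E)-4,8-dimethyl-12-{[(triisopropylsilyl)oxy]methyl}-13-(trimethylsilyl)trideca-4,8,12-trien-1-yl]-1,3-dioxolane, via acetal Grignard reagent 9 (not isolated)
Conditions: 8, Mg, THF, 25 °C; then 7, Li2CuCl4 (3 mol%), THF, −78 to −10 °C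
Reagents that add atoms: none
Why: Copper-catalysed Grignard cross-coupling of a primary allylic bromide, which with fast addition at low temperature in THF should substitute at the primary carbon C13 (not at C11) with retention of the alkene geometry, the γ-acetal Grignard reagent being stable below 30 °C.

Step 6
Reactants: 10 vinylsilane acetal
Product: 11 2-[(4E,8Z,12E)-13-iodo-4,8-dimethyl-12-{[(triisopropylsilyl)oxy]methyl}trideca-4,8,12-trien-1-yl]-1,3-dioxolane
Conditions: NIS (1.3 equiv), MeCN/ClCH2CN (4:1), 0 °C, dark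
Reagents that add atoms: N-iodosuccinimide O=C1CCC(=O)N1I
Why: Electrophilic ipso-iododesilylation, in which attack of iodonium at the silicon-bearing carbon is directed by the β-silyl effect and loss of Me3Si should give the alkenyl iodide with retention (I cis to C5), the other trisubstituted alkenes reacting far more slowly with NIS in the absence of a nucleophile.

Step 7
Reactants: 11 iodo acetal
Product: 12 (5E,9Z,13E)-14-iodo-5,9-dimethyl-13-{[(triisopropylsilyl)oxy]methyl}tetradeca-5,9,13-trienal (C15 aldehyde)
Conditions: PPTS (0.2 equiv), acetone/H2O (10:1), 50 °C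
Reagents that add atoms: water O
Why: Acid-catalysed acetal hydrolysis under conditions that the TIPS ether and the alkenyl iodide should tolerate.

Step 8
Reactants: 12 aldehyde
Product: 13 (2R,5E,9Z,13E)-2-chloro-14-iodo-5,9-dimethyl-13-{[(triisopropylsilyl)oxy]methyl}tetradeca-5,9,13-trienal (chloride on C1)
Conditions: NCS (1.2 equiv), (2S,5S)-2,5-diphenylpyrrolidine (10 mol%), CH2Cl2, 0 °C to rt; pentane filtration, used at once
Reagents that add atoms: N-chlorosuccinimide O=C1CCC(=O)N1Cl
Why: Enamine-mediated organocatalytic α-chlorination of the aldehyde, in which the C2-symmetric pyrrolidine controls the face of the enamine that is chlorinated and so sets C1 (R at this stage).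

Step 9
Reactants: 13 α-chloro aldehyde; 14 5-bromo-2-methylpent-2-ene
Product: 16 (6S,7R,10E,14Z,18E)-7-chloro-19-iodo-2,10,14-trimethyl-18-{[(triisopropylsilyl)oxy]methyl}nonadeca-2,10,14,18-tetraen-6-ol (anti chlorohydrin drawn), via homoprenyl Grignard reagent 15 (not isolated)
Conditions: 14, Mg, THF; then 13, THF, −78 °C; aq. NH4Cl at −78 °C
Reagents that add atoms: none
Why: Grignard 1,2-addition at −78 °C should outrun enolisation and any reaction at the alkenyl iodide, and the dipole-minimised transition state should favour the anti chlorohydrin, whose carbinol centre is removed in step 10.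

Step 10
Reactants: 16 chlorohydrin
Product: 17 (7R,10E,14Z,18E)-7-chloro-19-iodo-2,10,14-trimethyl-18-{[(triisopropylsilyl)oxy]methyl}nonadeca-2,10,14,18-tetraen-6-one (C15 ketone, C1 chloride)
Conditions: Dess–Martin periodinane, NaHCO3, CH2Cl2, 0 °C to rt; short silica plug
Reagents that add atoms: none
Why: Dess–Martin oxidation under buffered, non-basic conditions should give the α-chloro ketone without epimerising C1.

Step 11
Reactants: 17 α-chloro ketone
Product: 18 (2R)-2-[(3E,7Z,11E)-12-iodo-3,7-dimethyl-11-{[(triisopropylsilyl)oxy]methyl}dodeca-3,7,11-trien-1-yl]-1-(4-methylpent-3-en-1-yl)cyclopropan-1-ol (ring = C15, C1, C2; carbinol carbon C15 either epimer)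
Conditions: CH2(ZnI)2 (2.5 equiv; from CH2I2, Zn, PbCl2 cat., THF), THF, 0 °C to rt; aq. NH4Cl
Reagents that add atoms: bis(iodozincio)methane I[Zn]C[Zn]I
Why: Nucleophilic cyclopropanation with a geminal dizinc reagent, in which addition to the activated carbonyl gives a β-zincio alkoxide whose C–Zn carbon displaces the neighbouring chloride in a 3-exo-tet SN2 closure with inversion at C1 (the descriptor stays R because the priorities change), giving the spatial arrangement of the target.

Step 12
Reactants: 18 cyclopropanol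
Product: 19 5-methyl-1-[(1R,3E,7Z,11E)-8,12-dimethyl-4-{[(triisopropylsilyl)oxy]methyl}cyclotetradeca-3,7,11-trien-1-yl]hex-4-en-1-one (macrocyclic C15 ketone)
Conditions: Pd2(dba)3 (5 mol%), XPhos (12 mol%), Cs2CO3 (2 equiv), toluene, 60 °C, syringe-pump addition of 18 over 12 h (final 1 mM)
Reagents that add atoms: none
Why: Proposed new method: oxidative addition of the alkenyl iodide to zerovalent palladium, iodide/alkoxide exchange with the caesium cyclopropoxide and strain-releasing β-carbon elimination of the less substituted C15–C2 bond should give a C2-palladated ketone (palladium homoenolate) that reductively eliminates onto C3; the closest known reaction type is the intermolecular palladium-catalysed ring-opening cross-coupling of cyclopropanols with aryl halides, here run intramolecularly with an alkenyl iodide. The 14-membered ring closes by C(sp3)–C(sp2) reductive elimination from a 15-membered alkyl(alkenyl)palladacycle, the new bond ending on a ring alkene carbon (endo with respect to C3=C4). No stereocentre is formed: C1 is a spectator of the C15–C2 cleavage and keeps its configuration, and the geometry of the alkenyl iodide is carried over with retention. The step needs cleavage of the bond to the CH2 carbon rather than C15–C1 (secured by the lower substitution of C2), reductive elimination faster than β-hydride loss to the α-methylene ketone (bulky biaryl phosphine), and ring closure faster than oligomerisation (slow addition, high dilution).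

Step 13
Reactants: 19 macrocyclic ketone
Product: 20 triisopropylsilyl ether of the target (C15=C16H2 installed)
Conditions: Cp2TiMe2 (3 equiv), toluene/THF, 65 °C, dark
Reagents that add atoms: dimethyltitanocene C[Ti](C)(C1C=CC=C1)C1C=CC=C1
Why: Petasis methylenation through Cp2Ti=CH2, a non-basic carbonyl olefination, should convert the enolisable ketone into the 1,1-disubstituted alkene without epimerising the adjacent stereocentre C1.

Step 14
Reactants: 20 silyl ether
Product: 21 [(1E,4R,7E,11Z)-7,11-dimethyl-4-(6-methylhepta-1,5-dien-2-yl)cyclotetradeca-1,7,11-trien-1-yl]methanol (target)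
Conditions: Bu4NF (1.5 equiv), THF, 0 °C to rt
Reagents that add atoms: none
Why: Fluoride-mediated cleavage of the silyl ether should free the allylic alcohol and leave the tetraene untouched.

**Compound list**

1 | nerylacetone, (5Z)-6,10-dimethylundeca-5,9-dien-2-one | CC(=O)CC/C=C(/C)CCC=C(C)C | starting material
2 | diethyl (5Z)-6,10-dimethylundeca-1,5,9-trien-2-yl phosphate | C=C(OP(=O)(OCC)OCC)CC/C=C(/C)CCC=C(C)C | intermediate
3 | lithium acetylide of (5Z)-6,10-dimethylundeca-5,9-dien-1-yne | [Li]C#CCC/C=C(/C)CCC=C(C)C | intermediate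
4 | [(5Z)-6,10-dimethylundeca-5,9-dien-1-yn-1-yl]trimethylsilane | C[Si](C)(C)C#CCC/C=C(/C)CCC=C(C)C | intermediate
5 | (2E,5Z)-6,10-dimethyl-2-[(trimethylsilyl)methylidene]undeca-5,9-dien-1-yl triisopropylsilyl ether | C[Si](C)(C)/C=C(/CO[Si](C(C)C)(C(C)C)C(C)C)CC/C=C(/C)CCC=C(C)C | intermediate
6 | (2E,6Z,10E)-2,6-dimethyl-10-{[(triisopropylsilyl)oxy]methyl}-11-(trimethylsilyl)undeca-2,6,10-trien-1-ol | C[Si](C)(C)/C=C(/CO[Si](C(C)C)(C(C)C)C(C)C)CC/C=C(/C)CC/C=C(\C)CO | intermediate
7 | [(1E,5Z,9E)-11-bromo-6,10-dimethyl-2-{[(triisopropylsilyl)oxy]methyl}undeca-1,5,9-trien-1-yl]trimethylsilane | C[Si](C)(C)/C=C(/CO[Si](C(C)C)(C(C)C)C(C)C)CC/C=C(/C)CC/C=C(\C)CBr | intermediate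
8 | 2-(2-bromoethyl)-1,3-dioxolane | BrCCC1OCCO1 | starting material
9 | [2-(1,3-dioxolan-2-yl)ethyl]magnesium bromide | Br[Mg]CCC1OCCO1 | intermediate
10 | 2-[(4E,8Z,12E)-4,8-dimethyl-12-{[(triisopropylsilyl)oxy]methyl}-13-(trimethylsilyl)trideca-4,8,12-trien-1-yl]-1,3-dioxolane | C[Si](C)(C)/C=C(/CO[Si](C(C)C)(C(C)C)C(C)C)CC/C=C(/C)CC/C=C(\C)CCCC1OCCO1 | intermediate
11 | 2-[(4E,8Z,12E)-13-iodo-4,8-dimethyl-12-{[(triisopropylsilyl)oxy]methyl}trideca-4,8,12-trien-1-yl]-1,3-dioxolane | I/C=C(/CO[Si](C(C)C)(C(C)C)C(C)C)CC/C=C(/C)CC/C=C(\C)CCCC1OCCO1 | intermediate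
12 | (5E,9Z,13E)-14-iodo-5,9-dimethyl-13-{[(triisopropylsilyl)oxy]methyl}tetradeca-5,9,13-trienal | I/C=C(/CO[Si](C(C)C)(C(C)C)C(C)C)CC/C=C(/C)CC/C=C(\C)CCCC=O | intermediate
13 | (2R,5E,9Z,13E)-2-chloro-14-iodo-5,9-dimethyl-13-{[(triisopropylsilyl)oxy]methyl}tetradeca-5,9,13-trienal | I/C=C(/CO[Si](C(C)C)(C(C)C)C(C)C)CC/C=C(/C)CC/C=C(\C)CC[C@@H](Cl)C=O | intermediate
14 | 5-bromo-2-methylpent-2-ene | BrCCC=C(C)C | starting material
15 | (4-methylpent-3-en-1-yl)magnesium bromide | Br[Mg]CCC=C(C)C | intermediate
16 | (6S,7R,10E,14Z,18E)-7-chloro-19-iodo-2,10,14-trimethyl-18-{[(triisopropylsilyl)oxy]methyl}nonadeca-2,10,14,18-tetraen-6-ol (anti isomer drawn) | I/C=C(/CO[Si](C(C)C)(C(C)C)C(C)C)CC/C=C(/C)CC/C=C(\C)CC[C@@H](Cl)[C@@H](O)CCC=C(C)C | intermediate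
17 | (7R,10E,14Z,18E)-7-chloro-19-iodo-2,10,14-trimethyl-18-{[(triisopropylsilyl)oxy]methyl}nonadeca-2,10,14,18-tetraen-6-one | I/C=C(/CO[Si](C(C)C)(C(C)C)C(C)C)CC/C=C(/C)CC/C=C(\C)CC[C@@H](Cl)C(=O)CCC=C(C)C | intermediate
18 | (2R)-2-[(3E,7Z,11E)-12-iodo-3,7-dimethyl-11-{[(triisopropylsilyl)oxy]methyl}dodeca-3,7,11-trien-1-yl]-1-(4-methylpent-3-en-1-yl)cyclopropan-1-ol (carbinol carbon either epimer) | I/C=C(/CO[Si](C(C)C)(C(C)C)C(C)C)CC/C=C(/C)CC/C=C(\C)CC[C@@H]1CC1(O)CCC=C(C)C | intermediate
19 | 5-methyl-1-[(1R,3E,7Z,11E)-8,12-dimethyl-4-{[(triisopropylsilyl)oxy]methyl}cyclotetradeca-3,7,11-trien-1-yl]hex-4-en-1-one | O=C(CCC=C(C)C)[C@H]1C/C=C(/CO[Si](C(C)C)(C(C)C)C(C)C)CC/C=C(/C)CC/C=C(\C)CC1 | intermediate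
20 | triisopropyl{[(1E,4R,7E,11Z)-7,11-dimethyl-4-(6-methylhepta-1,5-dien-2-yl)cyclotetradeca-1,7,11-trien-1-yl]methoxy}silane | C=C(CCC=C(C)C)[C@H]1C/C=C(/CO[Si](C(C)C)(C(C)C)C(C)C)CC/C=C(/C)CC/C=C(\C)CC1 | intermediate
21 | [(1E,4R,7E,11Z)-7,11-dimethyl-4-(6-methylhepta-1,5-dien-2-yl)cyclotetradeca-1,7,11-trien-1-yl]methanol | C=C(CCC=C(C)C)[C@H]1C/C=C(/CO)CC/C=C(/C)CC/C=C(\C)CC1 | target

**Step count and risks**

Total steps: 14. Longest linear sequence: 14 steps, from nerylacetone 1.

Steps most likely to fail:

1. Step 12 (proposed new method). What may go wrong: β-hydride elimination from the C2-palladated ketone to the α-methylene ketone (with loss or, if it is reversible, erosion of C1), and intermolecular coupling in competition with ring closure. Fallback with known chemistry, from 18 back to 19: the C–C cleavage is taken off palladium. Cyclopropanol 18 is deprotonated with EtZnI (THF, 0 °C to rt); the iodozinc cyclopropoxide opens at its less substituted bond to the β-zincated ketone, zinc homoenolate F1. F1 is added slowly to PdCl2(dppf) (5 mol%) in THF/DMA at 40 °C under high dilution, where a Negishi alkyl–alkenyl coupling should close the ring to 19.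

2. Step 11. What may go wrong: slow addition of the dizinc reagent to the ketone carbonyl, so that enolisation (erosion at C1) or reductive loss of chloride takes over. Fallback from 13 back to 19, moving the cyclopropanation to the aldehyde, the substrate class on which it is established: α-chloro aldehyde 13 and CH2(ZnI)2 (THF, 0 °C) should give the trans secondary cyclopropanol F2. Ring-opening macrocyclisation of F2 under the conditions of step 12 (or through its zinc homoenolate, as above) should give macrocyclic aldehyde F3, with C1 now α to a formyl group. Addition of Grignard reagent 15 at −78 °C gives carbinol F4 (both epimers), and Dess–Martin oxidation returns to ketone 19.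

3. Step 2. What may go wrong: poor turnover with polymeric formaldehyde, or incomplete regiocontrol in the oxidative cyclisation. Fallback from 4 back to 5, stoichiometric in titanium: 4 is converted with Ti(Oi-Pr)4 and i-PrMgCl (2 equiv, Et2O, −50 °C) into its titanacyclopropene, a species known to add aldehydes at the carbon remote from silicon. Monomeric formaldehyde (from cracked paraformaldehyde) and aqueous work-up should give allylic alcohol F5 with the same cis relationship of H and CH2OH, and TIPSCl/imidazole (DMF) gives 5.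

**Further compounds**

F1 | step 12 | iodozinc homoenolate, [(2S)-2-(C14 chain)-3-oxo-7-methyloct-6-en-1-yl]zinc iodide (β-zincated form of ketone 19 precursor, C2–ZnI) | I/C=C(/CO[Si](C(C)C)(C(C)C)C(C)C)CC/C=C(/C)CC/C=C(\C)CC[C@H](C[Zn]I)C(=O)CCC=C(C)C
F2 | step 11 | (1R,2R)-trans-2-[(3E,7Z,11E)-12-iodo-3,7-dimethyl-11-{[(triisopropylsilyl)oxy]methyl}dodeca-3,7,11-trien-1-yl]cyclopropan-1-ol | I/C=C(/CO[Si](C(C)C)(C(C)C)C(C)C)CC/C=C(/C)CC/C=C(\C)CC[C@@H]1C[C@H]1O
F3 | step 11 | (1R,3E,7Z,11E)-8,12-dimethyl-4-{[(triisopropylsilyl)oxy]methyl}cyclotetradeca-3,7,11-triene-1-carbaldehyde | O=C[C@H]1C/C=C(/CO[Si](C(C)C)(C(C)C)C(C)C)CC/C=C(/C)CC/C=C(\C)CC1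
F4 | step 11 | 5-methyl-1-[(1R,3E,7Z,11E)-8,12-dimethyl-4-{[(triisopropylsilyl)oxy]methyl}cyclotetradeca-3,7,11-trien-1-yl]hex-4-en-1-ol (carbinol epimers) | OC(CCC=C(C)C)[C@H]1C/C=C(/CO[Si](C(C)C)(C(C)C)C(C)C)CC/C=C(/C)CC/C=C(\C)CC1
F5 | step 2 | (2E,5Z)-6,10-dimethyl-2-[(trimethylsilyl)methylidene]undeca-5,9-dien-1-ol | C[Si](C)(C)/C=C(/CO)CC/C=C(/C)CCC=C(C)C
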